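## Structural features

The target is a flavone: a benzo-fused γ-pyranone (rings A and C) that carries ring B on C2 through a single C2–C1' bond. It has no stereocentre, so no question of neighbouring stereocentres arises. Ring A is fully substituted, with methoxy groups on C5, C7 and C8 and the only free hydroxyl on C6, para to the ring oxygen O1. Ring B bears 2'-OH and 6'-OMe, so C1' lies between two oxygens that must be told apart. The fragile points are three. Pyranone C2 takes up hydroxide with ring opening to a 1,3-diketone which, with a free 2'-OH, can close again onto either ring. The 6-hydroxy-5,7,8-trimethoxy ring is a para-alkoxyphenol open to oxidation. Methyl ethers next to carbonyl groups are cleaved by strong Lewis acids. The real difficulty is twofold: the placing of five oxygens on ring A, and a doubly ortho-hindered C2–C1' bond whose two neighbours on ring B differ. The route uses the fact that, with ring B on C2, the 2'-oxygen sits one carbon away from C3. A carboxyl on C3, esterified with the ring B phenol, holds C1' (marked by bromine between its two oxygens) over C2–H of ring C, so that C2–C1' forms as a six-membered lactone closure; the bridging carbon is later lost as carbon dioxide.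

## Logic of the disconnections

**16 ⇒ 15.** The O6–CH2Ph bond is cut. The oxidation-prone 6-hydroxyl is thus masked until the last step, and the mask comes off under neutral conditions that cannot open the pyranone. The forward step must spare the C2=C3 bond and the free 2'-hydroxyl.

**15 ⇒ 13 (through 14).** A one-carbon bridge is put back: the C3–carboxyl bond and the acyl–O2' bond. This ties ring B to ring C in a rigid tetracycle and prepares the intramolecular bond formation. The forward demand is heavy. The lactone must be opened at its acyl carbon and not at C2, the hydroxy acid must never be set free (it would close again), and the carboxylate must lose carbon dioxide without excess base.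

**13 ⇒ 12.** The C2–C1' bond is cut, which opens the lactone ring. A doubly ortho-hindered intermolecular union becomes a ring closure, and the two ortho oxygens of ring B are already distinct (one in the ester, one a methyl ether). The forward step needs insertion of palladium into a hindered C–Br bond and cleavage of C2–H, without loss of the activated aryl ester. The design of 12 is kept on three grounds. Bromine suffices and is sold in the right place in 10. C2 stays unsubstituted. The benzyl ether on O6 passes every later step and is removed last.

**12 ⇒ 9 + 10 (through 11).** The acyl–oxygen bond of the ester is cut. Two fragments of similar size result, one of them commercial. The forward acylation must avoid attack of the phenoxide on C2 of the pyranone.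

**9 ⇒ 8 ⇒ 6 (through 7).** The carboxyl is taken back to the aldehyde level. Then O1–C2, C2–C3 and C3–CHO are cut, so that ring C falls back to an acetyl group next to a phenol. Two carbons come from a formamide. The forward step needs a ring A without free positions, which 6 provides.

**6 ⇒ 5 ⇒ 3 (through 4).** The O–benzyl bond is cut, then the aryl C–O bond para to the phenol. This removes the fifth oxygen and leaves a compound with one free ring position, para to the hydroxyl. The forward steps need para-selective hydroxylation, and alkylation of the non-chelated hydroxyl only.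

**3 ⇒ 2 ⇒ 1.** The aryl–acetyl bond is cut with the phenol returned to its methyl ether, then one O–methyl bond. The symmetric 2 has two equivalent free positions, so acylation has no regiochemical choice. The forward demand is cleavage of only the methoxy group crowded between the acetyl group and a second methoxy group.

## Other disconnections considered

**Alternative 1:** The cut is the C4a–C8a bond of ring A, which is built de novo and leads to the phenol A1. In the forward sense a functionalised alkenyl-lithium reagent adds to dimethyl squarate A3 and the alkoxide is silylated to give the cyclobutenone A2. Heating should open A2 to a dienylketene that closes by 6π electrocyclisation and tautomerises to A1.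
- In favour: every oxygen of ring A is placed by construction. O6 alone carries silicon, the hydroxyl that becomes O1 is free, and the future C4 stands beside it at the aldehyde level. No para-hydroxylation and no selective demethylation are needed. In regiocontrol of ring A this is better than the chosen plan.
- Against: it solves ring A only. The hindered C2–C1' bond and the 2'-OH/6'-OMe distinction remain, so A1 would still have to be carried into ring C and joined to ring B, possibly by the same lactone-bridged arylation. The alkenyl-lithium is not a shelf reagent, and acetal and silyl ether must survive the thermolysis.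
- Comparison: the mechanism is a catalyst-free pericyclic cascade, equal in reliability to the early steps chosen here. Ring A would take about three steps against four, equal or slightly better. The whole synthesis would not be shorter.

**Alternative 2:** The cut is the C5–C6 bond. Ring A is unravelled into a side chain on a 2-aryl-4-pyranone, the keto ester A5. In the forward sense base forms the enolate at the benzyloxy-bearing carbon of A5, which attacks the ester carbon in a 6-exo-trig Claisen closure. Aromatisation gives the flavone A4. Double O-methylation and hydrogenolysis of both benzyl ethers would finish.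
- In favour: ring B and the pyranone are in place before ring A exists. O2' is a benzyl ether, so no closure onto the wrong ring is possible. After the key step only two ordinary steps remain and no carbon has to be excised. This end game is better than that of the chosen plan.
- Against: A5 is harder to reach than anything in the chosen route, and the hindered aryl–carbon bond is only moved into its synthesis. The methine between ketone and pyranone is the more acidic site, so the required enolate is the minor one. Alkoxide bases can open the pyranone. The chelated 5-OH methylates sluggishly.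
- Comparison: classical carbonyl chemistry without a precious metal, equal in principle. In step count it is probably longer overall.

**Alternative 3:** The cuts are C1'–C2' and C1'–C6'. Ring B is reduced to the methyl carbon of the 2-methylchromone A7 plus dimethyl glutarate A8. A7 should be available from 6 in two steps. Its lateral anion is acylated by A8, and the acidic methylene so formed closes onto the second ester (6-exo-trig) to give the cyclohexanedione A6. Mono-O-methylation and dehydrogenation would lead to 15.
- In favour: no biaryl-type coupling is needed, since C1' is built as a carbanion centre. The two ortho oxygens are distinguished by desymmetrising a symmetric 1,3-dione, at no cost and with no carbon to remove. On this point and on end-game safety it is the better plan. It shares 1 to 6 and would have about the same step count, so it is equal there.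
- Against: the lateral anion can attack another pyranone or condense with itself. Several equivalents of strong base are needed. The aromatisation of a 2-substituted cyclohexane-1,3-dione next to a benzyl ether and an electron-rich ring A is the weak point.
- Comparison: the chosen plan has closer analogies for its bond-forming event, and the alternative has the simpler path after it. Neither is secured in advance.

Key step: step 8

Remark on the chemistry: the target has no stereocentre. The names and structures of 12 and 13 agree atom for atom and need no correction. The hydroxide opening of 13 is the least secure point and is treated under the uncertain steps.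

## Route

Step 1
Reactants: 1 3,4,5-trimethoxyphenol
Product: 2 1,2,3,5-tetramethoxybenzene
Conditions: MeI, K2CO3, acetone, reflux
Reagents that add atoms: iodomethane, CI
Why: Williamson O-methylation of the only free phenol; it makes the ring symmetric so that the next acylation has no regiochemical choice.

Step 2
Reactants: 2 1,2,3,5-tetramethoxybenzene
Product: 3 1-(2-hydroxy-3,4,6-trimethoxyphenyl)ethan-1-one
Conditions: AcCl, AlCl3, Et2O, 0 °C → reflux; aq. HCl
Reagents that add atoms: acetyl chloride, CC(=O)Cl
Why: Friedel–Crafts acylation at one of the two equivalent free positions; AlCl3 chelated by the new carbonyl should then cleave the ortho methoxy group crowded between the acetyl group and a second methoxy group, as is usual for 2,3,4,6-tetraoxygenated acetophenones, to give the hydrogen-bonded phenol.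

Step 3
Reactants: 3 1-(2-hydroxy-3,4,6-trimethoxyphenyl)ethan-1-one
Product: 5 1-(2,5-dihydroxy-3,4,6-trimethoxyphenyl)ethan-1-one, via aryl sulfate 4 (not isolated)
Conditions: K2S2O8, aq. KOH, 10–20 °C; then aq. HCl, 90 °C, N2
Reagents that add atoms: potassium peroxodisulfate, [K+].[K+].[O-]S(=O)(=O)OOS(=O)(=O)[O-]
Why: Elbs persulfate oxidation; the phenoxide is attacked at the only free ring carbon, which lies para to its oxygen, and acid hydrolysis of the sulfate 4 frees the hydroquinone.

Step 4
Reactants: 5 1-(2,5-dihydroxy-3,4,6-trimethoxyphenyl)ethan-1-one
Product: 6 1-[3-(benzyloxy)-6-hydroxy-2,4,5-trimethoxyphenyl]ethan-1-one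
Conditions: BnBr (1.05 equiv), K2CO3, DMF, rt
Reagents that add atoms: benzyl bromide, BrCc1ccccc1
Why: Williamson etherification; the hydroxyl ortho to the acetyl group is chelated and poorly nucleophilic, so one equivalent of halide with a mild base should alkylate only the other one.

Step 5
Reactants: 6 1-[3-(benzyloxy)-6-hydroxy-2,4,5-trimethoxyphenyl]ethan-1-one
Product: 8 6-(benzyloxy)-5,7,8-trimethoxy-4-oxo-4H-chromene-3-carbaldehyde, via iminium chloride 7 (not isolated)
Conditions: POCl3, DMF, 0 → 55 °C; then ice/H2O
Reagents that add atoms: N,N-dimethylformamide, CN(C)C=O; water, O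
Why: Vilsmeier–Haack double formylation of the methyl ketone, ring closure by the phenol with loss of dimethylamine, and hydrolysis of 7 to the 3-formylchromone; the fully substituted ring offers no position for ring formylation.

Step 6
Reactants: 8 6-(benzyloxy)-5,7,8-trimethoxy-4-oxo-4H-chromene-3-carbaldehyde
Product: 9 6-(benzyloxy)-5,7,8-trimethoxy-4-oxo-4H-chromene-3-carboxylic acid
Conditions: NaClO2, NaH2PO4, 2-methylbut-2-ene, t-BuOH/THF/H2O, 0 °C → rt
Reagents that add atoms: sodium chlorite, [Na+].[O-]Cl=O
Why: Pinnick oxidation at buffered, weakly acidic pH with a hypochlorite scavenger; this is the usual way from 3-formylchromones to the acids and avoids the base that would open the pyranone.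

Step 7
Reactants: 9 6-(benzyloxy)-5,7,8-trimethoxy-4-oxo-4H-chromene-3-carboxylic acid; 10 2-bromo-3-methoxyphenol
Product: 12 2-bromo-3-methoxyphenyl 6-(benzyloxy)-5,7,8-trimethoxy-4-oxo-4H-chromene-3-carboxylate, via acid chloride 11 (not isolated)
Conditions: (COCl)2, DMF (cat.), CH2Cl2, 0 °C → rt; then 10, pyridine, CH2Cl2, 0 °C → rt
Reagents that add atoms: none
Why: Acid chloride formation followed by O-acylation of the phenol; the weak base pyridine at low temperature keeps the phenoxide concentration small, which should suppress conjugate addition to C2.

Step 8
Reactants: 12 2-bromo-3-methoxyphenyl 6-(benzyloxy)-5,7,8-trimethoxy-4-oxo-4H-chromene-3-carboxylate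
Product: 13 9-(benzyloxy)-1,8,10,11-tetramethoxy-6H,7H-chromeno[4,3-b]chromene-6,7-dione
Conditions: Pd(OAc)2 (10 mol%), PCy3·HBF4 (20 mol%), potassium pivalate (2.5 equiv), DMA (dry, degassed), 110 °C
Reagents that add atoms: none
Why: Zerovalent palladium formed in situ should insert into the only C–Br bond of 12, and after bromide–pivalate exchange the arylpalladium pivalate, held over ring C by the ester, should cleave the acidic C2–H bond by concerted metalation–deprotonation and then form C2–C1' by reductive elimination from a seven-membered palladacycle. Carbopalladation of C2=C3 with aryl going to C2, followed by base-assisted loss of the C2 hydrogen from the palladium enolate, would lead to the same product. The closest known reaction type is the intramolecular direct arylation of 2-haloaryl esters of arene- and heteroarenecarboxylic acids to fused coumarin-type lactones, together with direct arylation at C2 of chromones. The new six-membered lactone ring (C2, C3, the carboxyl carbon, the ester oxygen, C2', C1') closes in a 6-endo sense with respect to C2=C3, both alkene carbons lying in the ring. No stereocentre is formed. The step needs chemoselectivity for C–Br over the acyl–oxygen bond, and site selectivity for C2: the tether brings no other C–H bond within reach, ring A has no hydrogen, and 5-exo attack at C3 would give a spiro alkylpalladium without β-hydrogen that should only revert. Dry potassium pivalate is chosen because it is too weak a nucleophile to cleave the activated ester or open the pyranone. The site of the new bond on ring B is fixed by the bromine between the two oxygens of 10.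

Step 9
Reactants: 13 9-(benzyloxy)-1,8,10,11-tetramethoxy-6H,7H-chromeno[4,3-b]chromene-6,7-dione
Product: 15 6-(benzyloxy)-2-(2-hydroxy-6-methoxyphenyl)-5,7,8-trimethoxy-4H-chromen-4-one, via potassium carboxylate 14 (not isolated)
Conditions: KOH (1.05 equiv), THF/H2O, 0 °C → rt; evaporate; then Cu2O (10 mol%), 1,10-phenanthroline (20 mol%), NMP/quinoline, 170 °C; AcOH work-up
Reagents that add atoms: none
Why: One equivalent of hydroxide should cleave the aryl ester by acyl substitution to the carboxylate 14 with a free phenol; 14 is never acidified, so the lactone cannot close again, and no excess base is left to open the pyranone. Copper-catalysed protodecarboxylation of a carboxylate flanked by an aryl group and a carbonyl group is a favourable case, and the organocopper at C3 should be protonated by the 2'-hydroxyl.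

Step 10
Reactants: 15 6-(benzyloxy)-2-(2-hydroxy-6-methoxyphenyl)-5,7,8-trimethoxy-4H-chromen-4-one
Product: 16 6,2'-dihydroxy-5,7,8,6'-tetramethoxyflavone [6-hydroxy-2-(2-hydroxy-6-methoxyphenyl)-5,7,8-trimethoxy-4H-chromen-4-one]
Conditions: H2 (1 atm), Pd/C (10%), EtOAc/MeOH, rt
Reagents that add atoms: none
Why: Hydrogenolysis of an aryl benzyl ether under neutral conditions; the flavone C2=C3 bond and the methyl ethers are inert at room temperature and one atmosphere, and the absence of base protects the 2'-hydroxyflavone from ring-opening isomerisation.

## Compound list

1 | 3,4,5-trimethoxyphenol | COc1cc(O)cc(OC)c1OC | starting material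
2 | 1,2,3,5-tetramethoxybenzene | COc1cc(OC)cc(OC)c1OC | intermediate
3 | 1-(2-hydroxy-3,4,6-trimethoxyphenyl)ethan-1-one | CC(=O)c1c(O)c(OC)c(OC)cc1OC | intermediate
4 | potassium 3-acetyl-4-hydroxy-2,5,6-trimethoxyphenyl sulfate | CC(=O)c1c(O)c(OC)c(OC)c(OS(=O)(=O)[O-])c1OC.[K+] | intermediate (not isolated)
5 | 1-(2,5-dihydroxy-3,4,6-trimethoxyphenyl)ethan-1-one | CC(=O)c1c(O)c(OC)c(OC)c(O)c1OC | intermediate
6 | 1-[3-(benzyloxy)-6-hydroxy-2,4,5-trimethoxyphenyl]ethan-1-one | CC(=O)c1c(O)c(OC)c(OC)c(OCc2ccccc2)c1OC | intermediate
7 | N-{[6-(benzyloxy)-5,7,8-trimethoxy-4-oxo-4H-chromen-3-yl]methylidene}-N-methylmethanaminium chloride | C[N+](C)=Cc1coc2c(OC)c(OC)c(OCc3ccccc3)c(OC)c2c1=O.[Cl-] | intermediate (not isolated)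
8 | 6-(benzyloxy)-5,7,8-trimethoxy-4-oxo-4H-chromene-3-carbaldehyde | O=Cc1coc2c(OC)c(OC)c(OCc3ccccc3)c(OC)c2c1=O | intermediate
9 | 6-(benzyloxy)-5,7,8-trimethoxy-4-oxo-4H-chromene-3-carboxylic acid | OC(=O)c1coc2c(OC)c(OC)c(OCc3ccccc3)c(OC)c2c1=O | intermediate
10 | 2-bromo-3-methoxyphenol | COc1cccc(O)c1Br | starting material
11 | 6-(benzyloxy)-5,7,8-trimethoxy-4-oxo-4H-chromene-3-carbonyl chloride | ClC(=O)c1coc2c(OC)c(OC)c(OCc3ccccc3)c(OC)c2c1=O | intermediate (not isolated)
12 | 2-bromo-3-methoxyphenyl 6-(benzyloxy)-5,7,8-trimethoxy-4-oxo-4H-chromene-3-carboxylate | COc1cccc(OC(=O)c2coc3c(OC)c(OC)c(OCc4ccccc4)c(OC)c3c2=O)c1Br | intermediate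
13 | 9-(benzyloxy)-1,8,10,11-tetramethoxy-6H,7H-chromeno[4,3-b]chromene-6,7-dione | COc1cccc2oc(=O)c3c(=O)c4c(OC)c(OCc5ccccc5)c(OC)c(OC)c4oc3c12 | intermediate
14 | potassium 6-(benzyloxy)-2-(2-hydroxy-6-methoxyphenyl)-5,7,8-trimethoxy-4-oxo-4H-chromene-3-carboxylate | COc1cccc(O)c1-c1oc2c(OC)c(OC)c(OCc3ccccc3)c(OC)c2c(=O)c1C(=O)[O-].[K+] | intermediate (not isolated)
15 | 6-(benzyloxy)-2-(2-hydroxy-6-methoxyphenyl)-5,7,8-trimethoxy-4H-chromen-4-one | COc1cccc(O)c1-c1cc(=O)c2c(OC)c(OCc3ccccc3)c(OC)c(OC)c2o1 | intermediate
16 | 6,2'-dihydroxy-5,7,8,6'-tetramethoxyflavone | COc1cccc(O)c1-c1cc(=O)c2c(OC)c(O)c(OC)c(OC)c2o1 | target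

## Step count and uncertain steps

Total step count: 10. Longest linear sequence: 10 steps (1 to 16); 10 enters as purchased in step 7.

**Step 8 (key step).** Oxidative addition at a bromide flanked by two oxygens is slow, and the ester must turn into its less favoured rotamer before palladium can reach C2. Protodebromination, cleavage of the activated aryl ester by carboxylate or traces of water, and unproductive attack at C3 may therefore outrun ring closure. Fallback, from 6 back to the route at 16: the tether is given up and C2–C1' is made by carbonyl condensation.
- Commercial 2-hydroxy-6-methoxybenzaldehyde is benzylated (BnBr, K2CO3, DMF) to 2-(benzyloxy)-6-methoxybenzaldehyde F1.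
- Claisen–Schmidt condensation of 6 with F1 (KOH, EtOH, rt) should give (2E)-1-[3-(benzyloxy)-6-hydroxy-2,4,5-trimethoxyphenyl]-3-[2-(benzyloxy)-6-methoxyphenyl]prop-2-en-1-one F2.
- Oxidative cyclisation (I2 cat., DMSO, 120 °C) should give 6-(benzyloxy)-2-[2-(benzyloxy)-6-methoxyphenyl]-5,7,8-trimethoxy-4H-chromen-4-one F3. Its benzyl ether on O2' excludes closure onto ring B.
- Hydrogenolysis of both benzyl ethers (H2, Pd/C, EtOAc/MeOH) then gives 16.

**Step 9.** This is the least secure step after the key step. Hydroxide may add to C2 in conjugate fashion instead of attacking the lactone carbonyl. The pyranone would then open, and later closure could take place through either phenol, which would scramble rings A and B. Even after correct opening, any acidification before decarboxylation would close the lactone again. Fallback, from 13 back to the route at 15: the double bond is saturated first, so that C2 carries hydrogen and cannot be substituted.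
- Conjugate reduction (LiBH(s-Bu)3, THF, −78 °C) should give cis-9-(benzyloxy)-1,8,10,11-tetramethoxy-6a,12a-dihydro-6H,7H-chromeno[4,3-b]chromene-6,7-dione F4. It is racemic, and its configuration does not matter because both centres are lost later.
- F4 is a true β-keto lactone. Neutral hydrolysis (wet DMSO, 130 °C) should open it, and the β-keto acid should lose carbon dioxide at once to give racemic 6-(benzyloxy)-2-(2-hydroxy-6-methoxyphenyl)-5,7,8-trimethoxy-2,3-dihydro-4H-chromen-4-one F5. At the flavanone level only the ring A oxygen can close the ring.
- Dehydrogenation (I2 cat., DMSO, 120 °C) returns to 15.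

**Step 3.** Elbs oxidations of electron-rich phenoxides tend to stop at low conversion, and the hydroquinone is easily oxidised further to quinone and polymeric material. Fallback, from 3 back to the route at 5: the oxygen is introduced through a carbon substituent.
- Rieche formylation at the only free position (Cl2CHOMe, TiCl4, CH2Cl2, 0 °C) should give 3-acetyl-4-hydroxy-2,5,6-trimethoxybenzaldehyde F6.
- Dakin oxidation of this para-hydroxybenzaldehyde (H2O2, aq. NaOH, 0 °C → rt), with hydrolysis of the aryl formate in the same flask, gives 5.

**Step 7.** The ortho-bromophenol is hindered and weakly nucleophilic. Conjugate addition of phenoxide or base to C2 of the very electrophilic acid chloride, with opening of the pyranone, may compete with O-acylation. Fallback, from 6 back to the route at 12, bypassing 8, 9 and 11: the ester is made by forming the acyl carbon from carbon monoxide.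
- Condensation of 6 with DMF dimethyl acetal (toluene, 90 °C) should give (2E)-1-[3-(benzyloxy)-6-hydroxy-2,4,5-trimethoxyphenyl]-3-(dimethylamino)prop-2-en-1-one F7.
- Iodine-induced cyclisation (I2, CHCl3, rt) should give 6-(benzyloxy)-3-iodo-5,7,8-trimethoxy-4H-chromen-4-one F8.
- Aryloxycarbonylation with 10 (Pd(OAc)2, Xantphos, CO 1 atm, Et3N, toluene, 80 °C) should insert selectively into the C–I bond, leave the hindered C–Br bond of 10 alone, and give 12.

## Further compounds

F1 | step 8 | 2-(benzyloxy)-6-methoxybenzaldehyde | COc1cccc(OCc2ccccc2)c1C=O
F2 | step 8 | (2E)-1-[3-(benzyloxy)-6-hydroxy-2,4,5-trimethoxyphenyl]-3-[2-(benzyloxy)-6-methoxyphenyl]prop-2-en-1-one | COc1cccc(OCc2ccccc2)c1/C=C/C(=O)c1c(O)c(OC)c(OC)c(OCc2ccccc2)c1OC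
F3 | step 8 | 6-(benzyloxy)-2-[2-(benzyloxy)-6-methoxyphenyl]-5,7,8-trimethoxy-4H-chromen-4-one | COc1cccc(OCc2ccccc2)c1-c1cc(=O)c2c(OC)c(OCc3ccccc3)c(OC)c(OC)c2o1
F4 | step 9 | cis-9-(benzyloxy)-1,8,10,11-tetramethoxy-6a,12a-dihydro-6H,7H-chromeno[4,3-b]chromene-6,7-dione (racemic, one enantiomer drawn) | COc1cccc2OC(=O)[C@@H]3C(=O)c4c(OC)c(OCc5ccccc5)c(OC)c(OC)c4O[C@@H]3c12
F5 | step 9 | 6-(benzyloxy)-2-(2-hydroxy-6-methoxyphenyl)-5,7,8-trimethoxy-2,3-dihydro-4H-chromen-4-one (racemic) | COc1cccc(O)c1C1CC(=O)c2c(OC)c(OCc3ccccc3)c(OC)c(OC)c2O1
F6 | step 3 | 3-acetyl-4-hydroxy-2,5,6-trimethoxybenzaldehyde | CC(=O)c1c(O)c(OC)c(OC)c(C=O)c1OC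
F7 | step 7 | (2E)-1-[3-(benzyloxy)-6-hydroxy-2,4,5-trimethoxyphenyl]-3-(dimethylamino)prop-2-en-1-one | CN(C)/C=C/C(=O)c1c(O)c(OC)c(OC)c(OCc2ccccc2)c1OC
F8 | step 7 | 6-(benzyloxy)-3-iodo-5,7,8-trimethoxy-4H-chromen-4-one | COc1c(OCc2ccccc2)c(OC)c(OC)c2occ(I)c(=O)c12
A1 | alternative 1 | 4-(tert-butyldimethylsilyloxy)-2-(dimethoxymethyl)-3,5,6-trimethoxyphenol | COC(OC)c1c(OC)c(O[Si](C)(C)C(C)(C)C)c(OC)c(OC)c1O
A2 | alternative 1 | 4-(tert-butyldimethylsilyloxy)-2,3-dimethoxy-4-[(1Z)-1,3,3-trimethoxyprop-1-en-1-yl]cyclobut-2-en-1-one (racemic) | COC(OC)/C=C(\OC)C1(O[Si](C)(C)C(C)(C)C)C(OC)=C(OC)C1=O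
A3 | alternative 1 | dimethyl squarate (3,4-dimethoxycyclobut-3-ene-1,2-dione) | COC1=C(OC)C(=O)C1=O
A4 | alternative 2 | 6-(benzyloxy)-2-[2-(benzyloxy)-6-methoxyphenyl]-5,7-dihydroxy-8-methoxy-4H-chromen-4-one | COc1cccc(OCc2ccccc2)c1-c1cc(=O)c2c(O)c(OCc3ccccc3)c(O)c(OC)c2o1
A5 | alternative 2 | methyl 2-[3-(benzyloxy)-1-methoxy-2-oxopropyl]-6-[2-(benzyloxy)-6-methoxyphenyl]-4-oxo-4H-pyran-3-carboxylate (racemic) | COC(=O)c1c(C(OC)C(=O)COCc2ccccc2)oc(-c2c(OC)cccc2OCc2ccccc2)cc1=O
A6 | alternative 3 | 6-(benzyloxy)-2-(2-hydroxy-6-oxocyclohex-1-en-1-yl)-5,7,8-trimethoxy-4H-chromen-4-one | O=C1CCCC(O)=C1c1cc(=O)c2c(OC)c(OCc3ccccc3)c(OC)c(OC)c2o1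
A7 | alternative 3 | 6-(benzyloxy)-5,7,8-trimethoxy-2-methyl-4H-chromen-4-one | Cc1cc(=O)c2c(OC)c(OCc3ccccc3)c(OC)c(OC)c2o1
A8 | alternative 3 | dimethyl glutarate (dimethyl pentanedioate) | COC(=O)CCCC(=O)OC
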